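The numbers in the tables are calculated with constants of no real substance, noise included.

**Hidden decay.** I cannot read E's survival off final yields: grey ends at 100% G, and that number says nothing about how E stood along the way. What the four flasks ask is how long E sits beside Z.

common to all: E 1 mol%

|  | Z | D | J | temperature | remark | time |
|---|---|---|---|---|---|---|
| grey | 0.010 M | 1.5 equiv | 0.50 equiv | −5 °C | run made earlier |  |
| amber | 0.0067 M | 1.5 equiv | 0.50 equiv | 6 °C | run made earlier |  |
| ochre | 0.015 M | 1.5 equiv | 0.50 equiv | −5 °C | run made earlier |  |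
| red | 0.010 M | 3 equiv | 0.50 equiv | 6 °C | run made earlier |  |
| midnight | 0.010 M | 1.50 equiv (fed, over 30 h) | 0.500 equiv |  | the addition at −20 °C, then warmed to 0 °C; the feed brings no volume worth counting | 6.0 d |
| summer | 0.010 M | 1.50 equiv (fed, over 30 h) | 0.500 equiv | 0 °C | all else is in the flask from the start; the feed brings no volume worth counting | 6.0 d |
| dusk | 0.010 M (fed, over 30 h) | 1.50 equiv | 0.500 equiv | 0 °C | all else is in the flask from the start; the feed brings no volume worth counting | 6.0 d |
| winter | 0.010 M | 1.50 equiv | 0.500 equiv | 0 °C | everything together at the start | 6.0 d |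

| run | time / d | G / % | Z / % |
|---|---|---|---|
| grey | 0.208 | 74 | 27 |
| grey | 0.500 | 88 | 13 |
| grey | 1.04 | 96 | 4 |
| grey | 1.67 | 96 | 2 |
| grey | 2.00 | 97 | 4 |
| grey | 3.00 | 100 | 3 |
| grey | 4.00 | 100 | 0 |
| amber | 0.417 | 80 | 21 |
| amber | 0.625 | 81 | 18 |
| amber | 0.833 | 89 | 13 |
| amber | 1.25 | 90 | 6 |
| amber | 2.08 | 97 | 3 |
| amber | 3.00 | 96 | 4 |
| amber | 5.00 | 98 | 0 |
| ochre | 0.625 | 96 | 3 |
| ochre | 1.25 | 99 | 0 |
| ochre | 2.08 | 99 | 0 |
| ochre | 3.00 | 101 | 2 |
| ochre | 4.00 | 99 | 1 |
| ochre | 5.00 | 101 | 0 |
| red | 0.417 | 100 | 2 |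
| red | 1.25 | 101 | 0 |
| red | 2.00 | 99 | 0 |
| red | 3.00 | 100 | 0 |
| red | 5.00 | 98 | 1 |

(scatter of a reading: 1.5 percentage points)



1. the flask with the highest amount of G, in percent of the Z charged ("all alike" if they lie within 1.5 percentage points) (midnight / summer / dusk / winter / all alike)
2. final G, as a percentage of the Z charged, in midnight
3. final G, as a percentage of the Z charged, in summer
4. final G, as a percentage of the Z charged, in dusk
5. final G, as a percentage of the Z charged, in winter

**Two times.** My measure is the exposure: the time integral of c_Z divided by the charge, in hours of full charge. With everything together at the start, it equals the lifetime of Z. Grey's first reading gives 3.81 h, and I carry this to 0 °C, a small step. In grey that lifetime lengthens to 11.0 h between the second and third readings. Part of that is D used up, but part may be E lost.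

In summer D arrives over 30 h. If D divides between Z and J as charged, c_Z falls evenly across the feed, so summer's exposure is 15.0 h, which is 3.94 times the lifetime.

**My reckoning.** Winter should stand highest and summer is the flask at risk. Midnight lies colder than any run so far, so I leave it open.

**The forecast.** It says all alike, with 99% in summer, and finds “no visible side path or loss of G”.

**The result.** Midnight gives 97.0%, summer 38.2%, dusk 96.6% and winter 99.4%, so the highest is winter.

    J + D + E → E + Q (k = 2.20 × 10⁵ M⁻² h⁻¹, Ea = 36.0 kJ mol⁻¹)
    Z + E → L (k = 21.0 M⁻¹ h⁻¹, Ea = 47.0 kJ mol⁻¹)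
    Z + D + E → E + G (k = 5.10 × 10⁵ M⁻² h⁻¹, Ea = 37.0 kJ mol⁻¹)
    J ⇌ X (K = 3.80, k = 0.0820 h⁻¹, Ea = 92.0 kJ mol⁻¹, ΔH = −8.00 kJ mol⁻¹)
    (constants at 0 °C)

**One reason.** The forecast parts from the flask at summer. The passing of Z + E into the off-cycle form L is the main reason: with that step struck out, summer gives 100% instead of 38.2%. At 6.00 d summer holds E at 0%, with Z at 60.8% and D at 71.3% of its charge, and at 60.0 d Z still stands at 60.8%.

**Second flask.** The neighbour flask is winter's recipe with 0.900 equiv of D. If D again divides between Z and J as charged, I reckon 40.0% of Z stays beyond its reach through 6.0 d. That is an exposure of about 57.6 h, or 15.1 times the lifetime and longer than the exposure I reckoned for summer, so I expect E to fail there too. The neighbour flask ends with E at 0.00726%, G at 69.5% and Z at 29.5%, which is less Z than I reckoned.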